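## Retrosynthetic overview
1. Calyxin A comes from its bis(aryl acetate). The C5–C3′ bond comes from a suprafacial aromatic Claisen shift of a chalcone 4′-O-(1-arylallyl) ether, so the C5 stereocentre is first stored as a C7–O stereocentre.
2. Key disconnection: the C7–O4′ bond. It is made by enantioselective iridium-catalysed branched O-allylation of the free chalcone with a cinnamyl carbonate.
3. The C5=C6 alkene of the Claisen substrate comes from cross-metathesis of the vinyl ether with an (S)-homoallylic alcohol that carries C3.
4. Building blocks: the chalcone from a Claisen–Schmidt condensation, the carbonate from cross-metathesis of 4-acetoxystyrene, and the alcohol from a Heck reaction followed by catalytic asymmetric allylboration.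
5. No ring is formed. All four benzene rings are bought.

Assumption: heptanoid carbons are numbered C1–C7 from the saturated arm (C3 carbinol, C5 benzylic, C7 next to the styryl ring), chalcone ring A carries primed numbers, and the catalyst antipodes named are those expected from the accepted facial models (both antipodes are commercial, so the other one is taken if a first run shows the opposite sense).

## Route

Step 1
Reactants: 1 4-iodophenol; 2 allyl alcohol
Product: 4 3-(4-hydroxyphenyl)propanal, via enol 3 (not isolated)
Conditions: Pd(OAc)2 (2 mol%), NaHCO3 (2.5 equiv), n-Bu4NCl (1 equiv), DMF, 45 °C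
Reagents that add atoms: none
Why: Heck reaction under phase-transfer (Jeffery) conditions: aryl–palladium adds to the terminal alkene carbon and β-hydride elimination toward the carbinol gives enol 3, which tautomerises to the aldehyde, the free phenol being tolerated by the weak base; no stereocentre is formed.

Step 2
Reactants: 4 3-(4-hydroxyphenyl)propanal; 5 allylboronic acid pinacol ester
Product: 7 4-[(3S)-3-hydroxyhex-5-en-1-yl]phenol, via borate ester 6 (not isolated)
Conditions: (R)-TRIP phosphoric acid (5 mol%), PhMe–CH2Cl2 (3:1), −30 °C; then H2O work-up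
Reagents that add atoms: none
Why: Chiral-phosphoric-acid-catalysed asymmetric allylboration: the acid hydrogen-bonds to a boronate oxygen and the formyl hydrogen in a closed chair (Zimmerman–Traxler) transition state and exposes one aldehyde face, which sets C3 as S (about 90% ee expected for this unbranched aldehyde), and the phenol does not react with the pinacol boronate.

Step 3
Reactants: 8 2′,4′-dihydroxy-6′-methoxyacetophenone; 9 4-acetoxybenzaldehyde
Product: 11 helichrysetin 4-acetate (E-chalcone), via aldol adduct 10 (not isolated)
Conditions: BF3·OEt2 (50 mol%), 1,4-dioxane, rt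
Reagents that add atoms: none
Why: Lewis-acid-mediated Claisen–Schmidt (crossed aldol) condensation: boron chelation of the 2′-hydroxy ketone promotes enolisation and holds the product in the open chalcone form, aldol 10 dehydrates to the conjugated E-enone, and the base-free medium keeps the aryl acetate.

Step 4
Reactants: 12 4-acetoxystyrene; 13 allyl methyl carbonate
Product: 14 (E)-3-(4-acetoxyphenyl)allyl methyl carbonate
Conditions: second-generation Hoveyda–Grubbs catalyst (2 mol%), 13 (3 equiv), CH2Cl2, 40 °C
Reagents that add atoms: none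
Why: Olefin cross-metathesis: excess 13 drives the styrene to the cross product, the aryl-conjugated alkene forms as the E isomer under thermodynamic control, and ester and carbonate groups are inert to the ruthenium carbene.

Step 5 (key C–O bond)
Reactants: 11 helichrysetin 4-acetate; 14 (E)-3-(4-acetoxyphenyl)allyl methyl carbonate
Product: 15 (R)-branched ether: chalcone 11 alkylated at O-4′ by the (1R)-1-(4-acetoxyphenyl)prop-2-en-1-yl group
Conditions: [Ir(cod)Cl]2 (2 mol%), (Ra,Rc,Rc)-O,O′-(1,1′-binaphthalene-2,2′-diyl) N,N-bis(1-phenylethyl)phosphoramidite (4 mol%; pre-activated with n-PrNH2, volatiles removed), 14 (1.2 equiv), THF, 25 °C, no added base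
Reagents that add atoms: none
Why: Proposed new method: salt-free, site-selective and branched-enantioselective iridium-catalysed O-allylation of an unprotected acylresorcinol; the cyclometalated monovalent iridium phosphoramidite complex adds oxidatively to 14 to give a trivalent iridium π-allyl and methyl carbonate, which loses CO2 to methoxide that deprotonates only the most acidic free phenol of 11 (O-4′, pKa about 7.5; O-2′ is locked in the hydrogen bond to the ketone), and the low steady-state concentration of this aryloxide attacks the aryl-bearing allyl terminus anti to the metal on the face left open by the ligand, which sets C7 as R, while the absence of alkali base avoids acetyl transfer and flavanone closure and the slight excess of 14 keeps the catalyst from re-ionising the product; the closest known reaction type is the iridium–phosphoramidite allylic etherification of cinnamyl carbonates with preformed alkali aryloxides, not yet shown for polyhydroxychalcones or for such stabilised aryloxides that are also good leaving groups.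

Step 6
Reactants: 15 (R)-branched ether; 7 4-[(3S)-3-hydroxyhex-5-en-1-yl]phenol
Product: 16 chalcone 11 alkylated at O-4′ by the (1R,2E,5S)-1-(4-acetoxyphenyl)-5-hydroxy-7-(4-hydroxyphenyl)hept-2-en-1-yl group
Conditions: second-generation Hoveyda–Grubbs catalyst (5 mol%), 7 (2 equiv), 1,4-benzoquinone (10 mol%), CH2Cl2, 40 °C
Reagents that add atoms: none
Why: Olefin cross-metathesis: the hindered secondary allylic ether 15 does not homodimerise, so the carbene derived from the unhindered alkene of 7 captures its vinyl group to give the E-1,2-disubstituted alkene, while the electron-poor enone, the free hydroxyl groups and both stereocentres (C7 R, C3 S) are untouched and benzoquinone suppresses hydride-induced alkene migration.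

Step 7
Reactants: 16 full-chain (7R,3S) ether
Product: 19 calyxin A, via dienone 17 (not isolated), via diacetate 18 (not isolated)
Conditions: PhCl (0.02 M), BHT (5 mol%), 120 °C, to full conversion; evaporate; then NH4OAc (8 equiv), degassed MeOH–H2O (4:1), rt
Reagents that add atoms: none
Why: Aromatic Claisen rearrangement followed by tautomerisation and neutral ester hydrolysis: the suprafacial [3,3] shift through the conformer with the C7 aryl group pseudo-equatorial turns the C7 (R) C–O stereocentre and the E-C5=C6 alkene into the C5 (R) C–C stereocentre and the E-styrene, the chelated 2′-hydroxy ketone fixes double-bond character in C3′–C4′ and so directs the shift to C3′, dienone 17 re-aromatises to 18, and NH4OAc in aqueous methanol then cleaves only the two aryl acetates without the base that would close the chalcone to a flavanone.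

## Compound list
1 | 4-iodophenol | Oc1ccc(I)cc1 | starting material
2 | allyl alcohol (prop-2-en-1-ol) | C=CCO | starting material
3 | 3-(4-hydroxyphenyl)prop-1-en-1-ol (enol, geometry not defined) | OC=CCc1ccc(O)cc1 | intermediate
4 | 3-(4-hydroxyphenyl)propanal | O=CCCc1ccc(O)cc1 | intermediate
5 | allylboronic acid pinacol ester (2-allyl-4,4,5,5-tetramethyl-1,3,2-dioxaborolane) | C=CCB1OC(C)(C)C(C)(C)O1 | starting material
6 | 4-{(3S)-3-[(4,4,5,5-tetramethyl-1,3,2-dioxaborolan-2-yl)oxy]hex-5-en-1-yl}phenol | C=CC[C@@H](OB1OC(C)(C)C(C)(C)O1)CCc1ccc(O)cc1 | intermediate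
7 | 4-[(3S)-3-hydroxyhex-5-en-1-yl]phenol | C=CC[C@@H](O)CCc1ccc(O)cc1 | intermediate
8 | 1-(2,4-dihydroxy-6-methoxyphenyl)ethanone (2′,4′-dihydroxy-6′-methoxyacetophenone) | COc1cc(O)cc(O)c1C(C)=O | starting material
9 | 4-acetoxybenzaldehyde (4-formylphenyl acetate) | CC(=O)Oc1ccc(C=O)cc1 | starting material
10 | 4-[3-(2,4-dihydroxy-6-methoxyphenyl)-1-hydroxy-3-oxopropyl]phenyl acetate (racemic aldol adduct) | COc1cc(O)cc(O)c1C(=O)CC(O)c1ccc(OC(C)=O)cc1 | intermediate
11 | 4-[(1E)-3-(2,4-dihydroxy-6-methoxyphenyl)-3-oxoprop-1-en-1-yl]phenyl acetate (helichrysetin 4-acetate) | COc1cc(O)cc(O)c1C(=O)/C=C/c1ccc(OC(C)=O)cc1 | intermediate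
12 | 4-acetoxystyrene (4-vinylphenyl acetate) | C=Cc1ccc(OC(C)=O)cc1 | starting material
13 | allyl methyl carbonate | C=CCOC(=O)OC | starting material
14 | (E)-3-(4-acetoxyphenyl)allyl methyl carbonate | COC(=O)OC/C=C/c1ccc(OC(C)=O)cc1 | intermediate
15 | 4-[(1R)-1-{4-[(2E)-3-(4-acetoxyphenyl)prop-2-enoyl]-3-hydroxy-5-methoxyphenoxy}prop-2-en-1-yl]phenyl acetate | COc1cc(O[C@H](C=C)c2ccc(OC(C)=O)cc2)cc(O)c1C(=O)/C=C/c1ccc(OC(C)=O)cc1 | intermediate
16 | 4-[(1R,2E,5S)-1-{4-[(2E)-3-(4-acetoxyphenyl)prop-2-enoyl]-3-hydroxy-5-methoxyphenoxy}-5-hydroxy-7-(4-hydroxyphenyl)hept-2-en-1-yl]phenyl acetate | COc1cc(O[C@H](/C=C/C[C@@H](O)CCc3ccc(O)cc3)c2ccc(OC(C)=O)cc2)cc(O)c1C(=O)/C=C/c1ccc(OC(C)=O)cc1 | intermediate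
17 | cyclohexa-2,4-dienone tautomer of 18 (C4′ ketone, C3′ sp3 bearing H and the heptenyl group, configuration at C3′ not defined) | COC1=CC(=O)C([C@@H](/C=C/c2ccc(OC(C)=O)cc2)C[C@@H](O)CCc2ccc(O)cc2)C(O)=C1C(=O)/C=C/c1ccc(OC(C)=O)cc1 | intermediate
18 | calyxin A diacetate (acetates on the styryl ring phenol and on the chalcone ring B phenol; C5 R, C3 S) | COc1cc(O)c([C@@H](/C=C/c2ccc(OC(C)=O)cc2)C[C@@H](O)CCc2ccc(O)cc2)c(O)c1C(=O)/C=C/c1ccc(OC(C)=O)cc1 | intermediate
19 | calyxin A, (2E)-1-{2,4-dihydroxy-3-[(1E,3R,5S)-5-hydroxy-1,7-bis(4-hydroxyphenyl)hept-1-en-3-yl]-6-methoxyphenyl}-3-(4-hydroxyphenyl)prop-2-en-1-one | COc1cc(O)c([C@@H](/C=C/c2ccc(O)cc2)C[C@@H](O)CCc2ccc(O)cc2)c(O)c1C(=O)/C=C/c1ccc(O)cc1 | target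

## Step count and risks
Total step count: 7. Longest linear sequence: 4 steps (for example 12 → 14 → 15 → 16 → 19). The other two branches, 1 → 4 → 7 and 8 → 11, are equally short.

**Step 5 (proposed new step).**
- Risk: the aryloxide of 11 is a weak nucleophile and a good leaving group. The branched ether may therefore re-ionise, which would erode the branched-to-linear ratio and the ee. Ring C-allylation or acetyl transfer may also compete.
- Fallback (known chemistry only): it sets out from 9 and 11 and comes back at 15.
  - Vinylmagnesium bromide adds to 9 in THF at −78 °C with a cold quench. This gives rac-4-(1-hydroxyprop-2-en-1-yl)phenyl acetate F1.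
  - Kinetic resolution with immobilised Candida antarctica lipase B and vinyl acetate in MTBE acetylates the R alcohol to 4-[(1R)-1-acetoxyprop-2-en-1-yl]phenyl acetate F3. It leaves 4-[(1S)-1-hydroxyprop-2-en-1-yl]phenyl acetate F2.
  - A Mitsunobu etherification of F2 with the acidic O-4′ phenol of 11 (PPh3, DIAD, PhMe, −20 °C) proceeds with inversion and gives the R ether 15.

**Step 7 (Claisen stage).**
- Risk: some shift to C5′, partial ionisation with loss of chirality transfer, or thermal flavanone closure.
- Fallback: it sets out from 16 and comes back at 18. It makes no compound outside the list (entry F0).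
  - Pd(PPh3)4 (5 mol%) in THF at rt to 40 °C replaces the pericyclic step by a Tsuji–Trost O-to-C allyl transfer.
  - Zerovalent palladium ionises the C7–O bond with inversion.
  - The released ambident aryloxide re-adds through C3′, anti to the metal, at the allyl terminus remote from the aryl group (C5).
  - O-attack is reversible, so the material funnels to 18 with the same C5 (R) configuration and the E-styrene.
  - The NH4OAc stage of step 7 follows.

**Step 3.**
- Risk: the activated aldehyde may alkylate the electron-rich ring of 8, or the boron chelate may resist hydrolysis.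
- Fallback: it sets out from 8 and comes back at 11.
  - O-4′ is masked with 3,4-dihydro-2H-pyran and PPTS in CH2Cl2. This gives 1-[2-hydroxy-6-methoxy-4-(tetrahydro-2H-pyran-2-yloxy)phenyl]ethanone F4.
  - A classical base-mediated Claisen–Schmidt condensation with 4-hydroxybenzaldehyde (KOH, EtOH, rt) gives (2E)-1-[2-hydroxy-6-methoxy-4-(tetrahydro-2H-pyran-2-yloxy)phenyl]-3-(4-hydroxyphenyl)prop-2-en-1-one F5.
  - Ac2O and pyridine at 0 °C acetylate the only unchelated phenol. This gives 4-{(1E)-3-[2-hydroxy-6-methoxy-4-(tetrahydro-2H-pyran-2-yloxy)phenyl]-3-oxoprop-1-en-1-yl}phenyl acetate F6.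
  - PPTS in MeOH at rt removes the acetal and gives 11.

## Further compounds
F1 | step 5 | rac-4-(1-hydroxyprop-2-en-1-yl)phenyl acetate | C=CC(O)c1ccc(OC(C)=O)cc1
F2 | step 5 | 4-[(1S)-1-hydroxyprop-2-en-1-yl]phenyl acetate | C=C[C@H](O)c1ccc(OC(C)=O)cc1
F3 | step 5 | 4-[(1R)-1-acetoxyprop-2-en-1-yl]phenyl acetate | C=C[C@@H](OC(C)=O)c1ccc(OC(C)=O)cc1
F0 | step 7 | none | none
F4 | step 3 | 1-[2-hydroxy-6-methoxy-4-(tetrahydro-2H-pyran-2-yloxy)phenyl]ethanone | COc1cc(OC2CCCCO2)cc(O)c1C(C)=O
F5 | step 3 | (2E)-1-[2-hydroxy-6-methoxy-4-(tetrahydro-2H-pyran-2-yloxy)phenyl]-3-(4-hydroxyphenyl)prop-2-en-1-one | COc1cc(OC2CCCCO2)cc(O)c1C(=O)/C=C/c1ccc(O)cc1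
F6 | step 3 | 4-{(1E)-3-[2-hydroxy-6-methoxy-4-(tetrahydro-2H-pyran-2-yloxy)phenyl]-3-oxoprop-1-en-1-yl}phenyl acetate | COc1cc(OC2CCCCO2)cc(O)c1C(=O)/C=C/c1ccc(OC(C)=O)cc1
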